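## Structural features

The target is an achiral C36 polyphenol built from five benzene rings: ring A (a pentasubstituted resorcinol monomethyl ether), ring B (a 1,3,5-trisubstituted phenol) and three 4-hydroxyphenyl rings (rings C). Rings A and B are joined by a CH2–CH2 bridge, and each ring C hangs on one CH2 link: two on ring A at C4 and C6, one on ring B at C5'. There is no stereocentre, so every problem is one of regiochemistry and of telling six oxygen functions apart (five free phenols and the methyl ether at C1 of ring A). Ring A carries carbon substituents on three neighbouring atoms (C4, C5, C6) and is crowded. On ring B the bridge, the hydroxyl and the benzyl group are all meta to one another, a pattern that electrophilic substitution of a phenol cannot produce. The molecule is electron-rich: the phenols oxidise readily in basic, aerated media, and each 4-hydroxybenzyl group on ring A can be detached again by strong acid. The real difficulty is to put two identical benzyl groups on C4 and C6 of ring A and none on C2, on ring B or on the phenol rings already present. The key step exploits that C4 is ortho to the C3 hydroxyl and para to the C1 methoxyl, and C6 is para to the hydroxyl and ortho to the methoxyl, so both are the innate nucleophilic sites of ring A. Ring B, with its meta benzyl group, is made beforehand by cross-coupling and silenced as a diacetate.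

## Logic of the disconnections

**18 ⇒ 17.** The two acetyl–oxygen bonds on ring B and its ring C are cut. Skeletally nothing is gained, but the esters are what keep these two rings silent in the preceding C–C bond formation. The forward step must be a mild deacylation that leaves the methyl ether and the three diarylmethane links intact and does not oxidise the five phenols.

**17 ⇒ 12 + two 13.** The C4–CH2 and C6–CH2 bonds of ring A are cut. These carbons are activated by both ring A oxygens, and the fragment released is the natural C7 unit. One operation removes two rings and takes ring A from pentasubstituted to 1,3,5-trisubstituted, leaving a bibenzyl with only meta relationships. The forward step must benzylate twice, at C4 and C6 and not at C2, on ring A only, with the electrophile from 13 not consuming itself.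

**12 ⇒ 10 (through 11).** The CH2–CH2 bridge is traced back to an alkyne and the free ring A hydroxyl to a benzyl ether. An alkyne joins two arenes without any geometric issue, and the benzyl ether falls in the same hydrogenation, so no protecting-group exchange is needed. The forward step must saturate the alkyne and cleave one benzyl ether without touching two aryl acetates or the diarylmethane.

**10 ⇒ 7 + 8 (through 9).** The aryl–CH2 bond at C5' of ring B is cut. This benzyl group is meta to the oxygen and to the bridge, so its position has to be dictated by a halogen. The forward step is an sp2–sp3 coupling that must tolerate aryl acetates and an internal alkyne, which calls for a neutral organozinc.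

**7 ⇒ 6 + 2.** The aryl–alkynyl bond at C1' of ring B is cut. In 2 the two meta positions carry different halogens, so no statistical mono-coupling of a symmetrical dihalide arises. The forward step must couple at iodine only, under conditions mild enough for the acetate.

**6 ⇒ 4 ⇒ 3.** The terminal alkyne carbon is removed (one-carbon homologation of an aldehyde), then the benzyl–oxygen bond. This leads back to a catalogue aldehyde that already has the hydroxyl and methoxyl of ring A in place. The forward steps are routine.

**2 ⇒ 1.** The acetyl–oxygen bond is cut, leading to a catalogue bromoiodophenol. The acetate is installed first so that it serves both as the protecting group through the couplings and as the deactivating group in the key step.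

## Other disconnections considered

**Alternative 1:** The cut runs across C5 and C6 of ring A, removing the C5–alkyne bond and the C6–CH2 bond at once. In the forward direction CsF would release an aryne from the silyl triflate A1. The copper acetylide formed from the ring B alkyne A2 and catalytic CuI would add at C5, the aryne carbon remote from the methoxyl. The arylcopper left at C6 would be trapped by 4-(benzyloxy)benzyl bromide A3 to give the penta-O-benzyl diarylalkyne A4, and one hydrogenation would then give 18.
- In its favour: the substitution sites are fixed by where the aryne sits, so C2 cannot be touched. On this point it is better than the chosen plan. The endgame is a single neutral hydrogenation with no differentiated esters and no base, which is equal to or slightly better than the chosen two-step finish.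
- Against it: A1 is a pentasubstituted ortho-silylaryl triflate that must already carry the C4 benzyl group, so one ring A benzylation and a lengthy silyl/triflate installation are still needed beforehand. The C4 benzyl group flanks C5 and sterically opposes the attack that the methoxyl favours electronically. The arylcopper can be protonated by A2 instead of benzylated, and trapping with benzylic halides is less established than with allylic ones.
- Comparison: mechanistically this is a polar three-component coupling, set against the chosen twofold Friedel–Crafts reaction. It is clearly longer overall, and its one demanding step rests on a precursor that costs more than the whole chosen route to 12.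

**Alternative 2:** The cut removes C4–CH2, C6–CH2 and the C5–vinyl bond together. In the forward direction 1-(benzyloxy)-3-iodo-5-methoxybenzene A5, two equivalents of 4-(benzyloxy)benzyl chloride A6 and the ring B styrene A7 would be combined under Pd(OAc)2, a triarylphosphine, norbornene A8 and Cs2CO3. Oxidative addition, insertion of A8, ortho C–H palladation and benzylation through tetravalent palladium would occur at both ortho positions. Extrusion of A8 and Heck termination with A7 would give the penta-O-benzyl (E)-stilbene A9, and hydrogenation would then give 18.
- In its favour: three ring A bonds form in one operation, and the iodine defines the sites, so C2 is excluded. This is better than the chosen plan on regiochemical certainty. A6 is a stable electrophile that cannot self-condense, unlike the quinone methide precursor, which is also better. The hydrogenation endgame is equal or better.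
- Against it: both ortho C–H bonds of A5 lie between the iodine-bearing carbon and an alkoxy group. Ortho palladation next to a meta substituent is the known weak point of this chemistry and would be needed twice. A6 can also enter direct Heck or homocoupling pathways with A7, and A7 needs its own cross-coupling sequence comparable to the chosen route to 10.
- Comparison: the step count is about equal, possibly one step shorter. The risk is concentrated in one multicomponent step on an unfavourable substitution pattern, whereas the chosen plan leans on the innate reactivity of ring A.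

**Alternative 3:** The cut opens ring A at C5–C6 and C2–C3, so ring A is built de novo. In the forward direction 4-[4-(benzyloxy)phenyl]butan-2-one A10 would add under KOC(CH3)3 through its internal alpha carbon to the beta carbon of the alpha-benzyl enoate A11. The methyl enolate would then close the ring by Claisen condensation to give the all-trans meso cyclohexane-1,3-dione A12. Its three stereocentres are transient. Dehydrogenation to the symmetrical resorcinol A13, mono-O-methylation and hydrogenolysis would follow.
- In its favour: the C4/C5/C6 pattern follows from connectivity alone, with no aromatic substitution regiochemistry, which is better than the chosen plan on positional fidelity. A10 is cheap. Because A13 is symmetrical, monomethylation raises no site question, which is equal to the chosen plan, where the monoether is bought.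
- Against it: A11 is a trisubstituted enoate, a poor Michael acceptor prone to gamma-deprotonation. The ketone can also react through its methyl enolate first. Aromatisation of a hindered dione must spare six benzylic CH2 groups, and monomethylation of A13 is statistical between mono- and diether. A11 requires homologation of a ring B aldehyde.
- Comparison: this is an anionic annulation followed by oxidation, set against electrophilic substitution. It is markedly longer and has more uncertain steps than the chosen plan.

Key step: step 7

Remark on the chemistry: ring A is numbered C1 (OCH3), C2 (H), C3 (OH), C4, C5 (bridge), C6. Ring B carries the bridge at C1', oxygen at C3' and the benzyl group at C5'. Every 4-oxygenated benzyl ring is called ring C.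

Remark on the chemistry: the connectivity of 12 and 17 was checked atom by atom against 18 and needs no correction. The design is tightened in how 12 is reached. An iodo/bromo pair on ring B replaces two equal halogens, which removes a statistical mono-coupling. The two acetates are carried from the building blocks while ring A is a benzyl ether, so the hydrogenation that saturates the bridge also frees the ring A phenol and no protecting-group exchange is needed. Compounds 1, 3, 8 and 13 are taken as catalogue chemicals.

## Route

Step 1
Reactants: 1 3-bromo-5-iodophenol
Product: 2 3-bromo-5-iodophenyl acetate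
Conditions: Ac2O, pyridine, 0 °C → rt
Reagents that add atoms: acetic anhydride, CC(=O)OC(C)=O
Why: O-acetylation of a phenol by nucleophilic acyl substitution; the acetate protects the ring B oxygen through the neutral palladium couplings and later deactivates ring B in the key step.

Step 2
Reactants: 3 3-hydroxy-5-methoxybenzaldehyde
Product: 4 3-(benzyloxy)-5-methoxybenzaldehyde
Conditions: BnBr, K2CO3, DMF, rt
Reagents that add atoms: benzyl bromide, BrCc1ccccc1
Why: Williamson ether synthesis on the phenoxide; benzyl is chosen because it is removed later by the same hydrogenation that saturates the alkyne, and it keeps the ring A phenol from exchanging acyl groups with the aryl acetates under base.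

Step 3
Reactants: 4 3-(benzyloxy)-5-methoxybenzaldehyde
Product: 6 1-(benzyloxy)-3-ethynyl-5-methoxybenzene, via diazoalkene 5 (not isolated)
Conditions: dimethyl (1-diazo-2-oxopropyl)phosphonate, K2CO3, MeOH, 0 °C → rt
Reagents that add atoms: dimethyl (1-diazo-2-oxopropyl)phosphonate, COP(=O)(OC)C(=[N+]=[N-])C(C)=O
Why: Ohira–Bestmann (Seyferth–Gilbert) homologation; methanolysis of the reagent gives the diazomethylphosphonate anion, which adds to the non-enolisable aldehyde and eliminates phosphate to diazoalkene 5, which loses N2 with a 1,2-hydrogen shift to the terminal alkyne.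

Step 4
Reactants: 6 1-(benzyloxy)-3-ethynyl-5-methoxybenzene; 2 3-bromo-5-iodophenyl acetate
Product: 7 3-{[3-(benzyloxy)-5-methoxyphenyl]ethynyl}-5-bromophenyl acetate
Conditions: PdCl2(PPh3)2 (2 mol %), CuI (4 mol %), Et3N, THF, rt, degassed
Reagents that add atoms: none
Why: Sonogashira coupling; oxidative addition of zerovalent palladium to the C–I bond is far faster than to the C–Br bond at room temperature, so only the iodide should couple, and an aryl acetate is not attacked by a tertiary amine under these anhydrous conditions.

Step 5
Reactants: 7 3-{[3-(benzyloxy)-5-methoxyphenyl]ethynyl}-5-bromophenyl acetate; 8 4-(chloromethyl)phenyl acetate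
Product: 10 3-[4-(acetyloxy)benzyl]-5-{[3-(benzyloxy)-5-methoxyphenyl]ethynyl}phenyl acetate, via [4-(acetyloxy)benzyl]zinc chloride 9 (not isolated)
Conditions: 8, Zn dust, LiCl, THF, 25 °C; then 7, Pd(OAc)2 (2 mol %), SPhos (4 mol %), THF, 25 → 40 °C
Reagents that add atoms: none
Why: LiCl-assisted insertion of zinc into the benzylic chloride gives an ester-tolerant benzylzinc chloride, and Negishi sp2–sp3 coupling with the aryl bromide places the benzyl group at the meta position fixed by the halogen; the medium is neutral, so both acetates and the internal alkyne should be spectators.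

Step 6
Reactants: 10 3-[4-(acetyloxy)benzyl]-5-{[3-(benzyloxy)-5-methoxyphenyl]ethynyl}phenyl acetate
Product: 12 3-[4-(acetyloxy)benzyl]-5-[2-(3-hydroxy-5-methoxyphenyl)ethyl]phenyl acetate, via O-benzyl bibenzyl 11 (not isolated)
Conditions: H2 (1 atm), 10% Pd/C, EtOAc–THF, rt
Reagents that add atoms: none
Why: Heterogeneous catalytic hydrogenation; the diarylalkyne is saturated first (11) and the benzyl aryl ether is then hydrogenolysed, while aryl acetates, the methyl ether and the diarylmethane are inert, and the aprotic neutral medium prevents acyl transfer to the freed phenol.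

Step 7
Reactants: 12 3-[4-(acetyloxy)benzyl]-5-[2-(3-hydroxy-5-methoxyphenyl)ethyl]phenyl acetate; 13 4-hydroxybenzyl alcohol
Product: 17 3-[4-(acetyloxy)benzyl]-5-{2-[3-hydroxy-2,6-bis(4-hydroxybenzyl)-5-methoxyphenyl]ethyl}phenyl acetate, via 4-methylidenecyclohexa-2,5-dien-1-one 14 (not isolated), via C6-monobenzyl intermediate 15 (not isolated), via C4-monobenzyl intermediate 16 (not isolated)
Conditions: TsOH·H2O (10 mol %), MeCN, 40 °C, Ar; 13 (2.3 equiv) in MeCN added by syringe pump over 6 h
Reagents that add atoms: none
Why: TsOH protonates the benzylic hydroxyl of 13 and loss of water gives the 4-hydroxybenzyl cation, the O-protonated form of para-quinone methide 14. Ring A of 12 adds through C6 (para to the free hydroxyl) or C4 (para to the methoxyl) to the exocyclic CH2 of 14 and loss of a proton restores the arene, giving 15 or 16; a second such event at the remaining site turns either isomer into 17. The closest known reaction type is the acid-promoted Friedel–Crafts C-benzylation of resorcinols and their monoethers by 4-hydroxybenzyl alcohol, the laboratory counterpart of the presumed biosynthetic benzylation. No ring is closed and no stereocentre is formed. The step needs ring A to react in preference to ring B, to rings C and to 13 itself, C4 and C6 in preference to C2, and carbon in preference to oxygen. Ring A is the only ring with two donor oxygens that reinforce each other, ring B and its ring C are weak donors as acetates, and the phenol rings of 13, 15, 16 and 17 are simple 4-alkylphenols that should be orders of magnitude less nucleophilic. C4 and C6 each have one para oxygen, whereas C2 has only ortho donors and is flanked by both oxygens, and any benzyl aryl ether formed at oxygen should revert under the acid and drain to the C-benzyl products. Slow addition of 13 keeps 14 dilute so that it is caught by ring A and not by another molecule of 13, and the limit of about 2.3 equivalents guards against a third benzylation at C2.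

Step 8
Reactants: 17 3-[4-(acetyloxy)benzyl]-5-{2-[3-hydroxy-2,6-bis(4-hydroxybenzyl)-5-methoxyphenyl]ethyl}phenyl acetate
Product: 18 3-{2-[3-hydroxy-2,6-bis(4-hydroxybenzyl)-5-methoxyphenyl]ethyl}-5-(4-hydroxybenzyl)phenol (CNP0204120.0)
Conditions: K2CO3 (0.5 equiv), MeOH, 0 °C → rt, Ar; then aq. NH4Cl
Reagents that add atoms: none
Why: Base-catalysed transesterification (methanolysis) of the two aryl acetates, which is far faster than any reaction of the methyl ether or the diarylmethane links; substoichiometric base, low temperature and exclusion of air protect the electron-rich phenolates from oxidation.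

## Compound list

1 | 3-bromo-5-iodophenol | Oc1cc(Br)cc(I)c1 | starting material
2 | 3-bromo-5-iodophenyl acetate | CC(=O)Oc1cc(Br)cc(I)c1 | intermediate
3 | 3-hydroxy-5-methoxybenzaldehyde | COc1cc(O)cc(C=O)c1 | starting material
4 | 3-(benzyloxy)-5-methoxybenzaldehyde | COc1cc(OCc2ccccc2)cc(C=O)c1 | intermediate
5 | 1-(benzyloxy)-3-(2-diazoethenyl)-5-methoxybenzene (diazoalkene) | COc1cc(OCc2ccccc2)cc(C=C=[N+]=[N-])c1 | intermediate (not isolated)
6 | 1-(benzyloxy)-3-ethynyl-5-methoxybenzene | COc1cc(OCc2ccccc2)cc(C#C)c1 | intermediate
7 | 3-{[3-(benzyloxy)-5-methoxyphenyl]ethynyl}-5-bromophenyl acetate | COc1cc(OCc2ccccc2)cc(C#Cc2cc(Br)cc(OC(C)=O)c2)c1 | intermediate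
8 | 4-(chloromethyl)phenyl acetate | CC(=O)Oc1ccc(CCl)cc1 | starting material
9 | [4-(acetyloxy)benzyl]zinc chloride | CC(=O)Oc1ccc(C[Zn]Cl)cc1 | intermediate (not isolated)
10 | 3-[4-(acetyloxy)benzyl]-5-{[3-(benzyloxy)-5-methoxyphenyl]ethynyl}phenyl acetate | COc1cc(OCc2ccccc2)cc(C#Cc2cc(OC(C)=O)cc(Cc3ccc(OC(C)=O)cc3)c2)c1 | intermediate
11 | 3-[4-(acetyloxy)benzyl]-5-{2-[3-(benzyloxy)-5-methoxyphenyl]ethyl}phenyl acetate (O-benzyl bibenzyl) | COc1cc(OCc2ccccc2)cc(CCc2cc(OC(C)=O)cc(Cc3ccc(OC(C)=O)cc3)c2)c1 | intermediate (not isolated)
12 | 3-[4-(acetyloxy)benzyl]-5-[2-(3-hydroxy-5-methoxyphenyl)ethyl]phenyl acetate | COc1cc(O)cc(CCc2cc(OC(C)=O)cc(Cc3ccc(OC(C)=O)cc3)c2)c1 | intermediate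
13 | 4-hydroxybenzyl alcohol | OCc1ccc(O)cc1 | starting material
14 | 4-methylidenecyclohexa-2,5-dien-1-one (para-quinone methide) | C=C1C=CC(=O)C=C1 | intermediate (not isolated)
15 | 3-[4-(acetyloxy)benzyl]-5-{2-[5-hydroxy-2-(4-hydroxybenzyl)-3-methoxyphenyl]ethyl}phenyl acetate (C6-monobenzyl) | COc1cc(O)cc(CCc2cc(OC(C)=O)cc(Cc3ccc(OC(C)=O)cc3)c2)c1Cc1ccc(O)cc1 | intermediate (not isolated)
16 | 3-[4-(acetyloxy)benzyl]-5-{2-[3-hydroxy-2-(4-hydroxybenzyl)-5-methoxyphenyl]ethyl}phenyl acetate (C4-monobenzyl) | COc1cc(O)c(Cc2ccc(O)cc2)c(CCc2cc(OC(C)=O)cc(Cc3ccc(OC(C)=O)cc3)c2)c1 | intermediate (not isolated)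
17 | 3-[4-(acetyloxy)benzyl]-5-{2-[3-hydroxy-2,6-bis(4-hydroxybenzyl)-5-methoxyphenyl]ethyl}phenyl acetate | COc1cc(O)c(Cc2ccc(O)cc2)c(CCc2cc(OC(C)=O)cc(Cc3ccc(OC(C)=O)cc3)c2)c1Cc1ccc(O)cc1 | intermediate
18 | 3-{2-[3-hydroxy-2,6-bis(4-hydroxybenzyl)-5-methoxyphenyl]ethyl}-5-(4-hydroxybenzyl)phenol (CNP0204120.0) | COc1cc(O)c(Cc2ccc(O)cc2)c(CCc2cc(O)cc(Cc3ccc(O)cc3)c2)c1Cc1ccc(O)cc1 | target

## Step count and least certain steps

Total step count: 8. Longest linear sequence: 7 steps (steps 2, 3, 4, 5, 6, 7 and 8, from 3 to 18).

**Step 7 (key step).** The most likely failure is loss of control over where and how often the quinone methide is captured: a third benzylation at C2, incomplete conversion that stops at 15 or 16, and self-condensation of 13 into oligomers that consume the electrophile. These follow because all three free positions of ring A are activated and every product still carries phenol rings. Recovered 15 and 16 could be resubmitted. The fallback replaces the electrophilic benzylation by halogenation and cross-coupling. It sets out from 12 and comes back to the route at 18: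
- Twofold bromination of 12 with N-bromosuccinimide (2.05 equiv, MeCN, 0 °C), which for 5-alkylresorcinol derivatives is expected at the two positions flanking the alkyl chain, should give 3-[4-(acetyloxy)benzyl]-5-[2-(2,6-dibromo-3-hydroxy-5-methoxyphenyl)ethyl]phenyl acetate F1.
- Acetylation (Ac2O, pyridine) should give the triacetate 3-[4-(acetyloxy)benzyl]-5-{2-[3-(acetyloxy)-2,6-dibromo-5-methoxyphenyl]ethyl}phenyl acetate F2.
- Twofold Negishi coupling with 9 (Pd(OAc)2, SPhos, THF, 50 °C) should give the pentaacetate 3-[4-(acetyloxy)benzyl]-5-(2-{3-(acetyloxy)-2,6-bis[4-(acetyloxy)benzyl]-5-methoxyphenyl}ethyl)phenyl acetate F3.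
- Methanolysis under the conditions of step 8 should give 18.

**Step 5.** The most likely failure is erosion of the benzylzinc reagent by Wurtz-type homocoupling or protonation during its formation, together with slow oxidative addition into the aryl bromide while the alkyne competes for the catalyst. Both leave 7 unconverted. Any acetate lost here could be restored with Ac2O/pyridine, since ring A is still a benzyl ether. The fallback changes the order of bond formation so that the Negishi coupling meets the more reactive C–I bond and no alkyne. It sets out from 2 and comes back at 10: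
- Coupling of 2 with 9 at the iodide (Pd(PPh3)4, THF, 0 °C → rt) should give 3-[4-(acetyloxy)benzyl]-5-bromophenyl acetate F4.
- Sonogashira coupling of F4 with 6 at the bromide (PdCl2(PPh3)2, CuI, Et3N, DMF, 70 °C) should give 10.

**Step 4.** The most likely failure is oxidative homocoupling of alkyne 6 under copper catalysis if air is not rigorously excluded, with minor coupling at the bromide or partial loss of the acetate if the reaction has to be warmed. The fallback builds the bridge by a Heck reaction instead. It sets out from 4 and comes back at 12 (through 11):
- Wittig methylenation of 4 (methyltriphenylphosphonium bromide, KOC(CH3)3, THF) should give 1-(benzyloxy)-3-ethenyl-5-methoxybenzene F5.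
- Iodide-selective Heck coupling with 2 (Pd(OAc)2, Bu4NCl, KOAc, DMF, 70 °C) should give 3-{(E)-2-[3-(benzyloxy)-5-methoxyphenyl]ethenyl}-5-bromophenyl acetate F6.
- Negishi coupling with 9 as in step 5 should give 3-[4-(acetyloxy)benzyl]-5-{(E)-2-[3-(benzyloxy)-5-methoxyphenyl]ethenyl}phenyl acetate F7.
- Hydrogenation under the conditions of step 6 should give 12.

**Step 6.** The most likely failure is stalling of the benzyl ether hydrogenolysis after the alkyne has been saturated. The causes would be catalyst poisoning by traces of phosphine, zinc or copper from the couplings and the slower hydrogenolysis in an aprotic solvent. The fallback separates the two events and removes the benzyl group by a Lewis acid. It sets out from 10 and comes back at 12: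
- The hydrogenation is stopped after uptake by the alkyne and 11 is isolated.
- The ether is cleaved with BCl3 and pentamethylbenzene (CH2Cl2, −78 °C), conditions under which aryl acetates and the aryl methyl ether should persist, to give 12.
- This fallback makes no compound outside the list (F0).

## Further compounds

F1 | step 7 | 3-[4-(acetyloxy)benzyl]-5-[2-(2,6-dibromo-3-hydroxy-5-methoxyphenyl)ethyl]phenyl acetate | COc1cc(O)c(Br)c(CCc2cc(OC(C)=O)cc(Cc3ccc(OC(C)=O)cc3)c2)c1Br
F2 | step 7 | 3-[4-(acetyloxy)benzyl]-5-{2-[3-(acetyloxy)-2,6-dibromo-5-methoxyphenyl]ethyl}phenyl acetate | COc1cc(OC(C)=O)c(Br)c(CCc2cc(OC(C)=O)cc(Cc3ccc(OC(C)=O)cc3)c2)c1Br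
F3 | step 7 | 3-[4-(acetyloxy)benzyl]-5-(2-{3-(acetyloxy)-2,6-bis[4-(acetyloxy)benzyl]-5-methoxyphenyl}ethyl)phenyl acetate | COc1cc(OC(C)=O)c(Cc2ccc(OC(C)=O)cc2)c(CCc2cc(OC(C)=O)cc(Cc3ccc(OC(C)=O)cc3)c2)c1Cc1ccc(OC(C)=O)cc1
F4 | step 5 | 3-[4-(acetyloxy)benzyl]-5-bromophenyl acetate | CC(=O)Oc1ccc(Cc2cc(Br)cc(OC(C)=O)c2)cc1
F5 | step 4 | 1-(benzyloxy)-3-ethenyl-5-methoxybenzene | COc1cc(OCc2ccccc2)cc(C=C)c1
F6 | step 4 | 3-{(E)-2-[3-(benzyloxy)-5-methoxyphenyl]ethenyl}-5-bromophenyl acetate | COc1cc(OCc2ccccc2)cc(/C=C/c2cc(Br)cc(OC(C)=O)c2)c1
F7 | step 4 | 3-[4-(acetyloxy)benzyl]-5-{(E)-2-[3-(benzyloxy)-5-methoxyphenyl]ethenyl}phenyl acetate | COc1cc(OCc2ccccc2)cc(/C=C/c2cc(OC(C)=O)cc(Cc3ccc(OC(C)=O)cc3)c2)c1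
F0 | step 6 | none | none
A1 | alternative 1 | 3-(benzyloxy)-2-[4-(benzyloxy)benzyl]-5-methoxy-6-(trimethylsilyl)phenyl trifluoromethanesulfonate | COc1cc(OCc2ccccc2)c(Cc2ccc(OCc3ccccc3)cc2)c(OS(=O)(=O)C(F)(F)F)c1[Si](C)(C)C
A2 | alternative 1 | 1-(benzyloxy)-3-[4-(benzyloxy)benzyl]-5-ethynylbenzene | C#Cc1cc(OCc2ccccc2)cc(Cc2ccc(OCc3ccccc3)cc2)c1
A3 | alternative 1 | 4-(benzyloxy)benzyl bromide | BrCc1ccc(OCc2ccccc2)cc1
A4 | alternative 1 | penta-O-benzyl diarylalkyne analogue of the target | COc1cc(OCc2ccccc2)c(Cc2ccc(OCc3ccccc3)cc2)c(C#Cc2cc(OCc3ccccc3)cc(Cc3ccc(OCc4ccccc4)cc3)c2)c1Cc1ccc(OCc2ccccc2)cc1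
A5 | alternative 2 | 1-(benzyloxy)-3-iodo-5-methoxybenzene | COc1cc(I)cc(OCc2ccccc2)c1
A6 | alternative 2 | 4-(benzyloxy)benzyl chloride | ClCc1ccc(OCc2ccccc2)cc1
A7 | alternative 2 | 1-(benzyloxy)-3-[4-(benzyloxy)benzyl]-5-ethenylbenzene | C=Cc1cc(OCc2ccccc2)cc(Cc2ccc(OCc3ccccc3)cc2)c1
A8 | alternative 2 | norbornene (bicyclo[2.2.1]hept-2-ene) | C1=CC2CCC1C2
A9 | alternative 2 | penta-O-benzyl (E)-stilbene analogue of the target | COc1cc(OCc2ccccc2)c(Cc2ccc(OCc3ccccc3)cc2)c(/C=C/c2cc(OCc3ccccc3)cc(Cc3ccc(OCc4ccccc4)cc3)c2)c1Cc1ccc(OCc2ccccc2)cc1
A10 | alternative 3 | 4-[4-(benzyloxy)phenyl]butan-2-one | CC(=O)CCc1ccc(OCc2ccccc2)cc1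
A11 | alternative 3 | methyl (2E)-2-[4-(benzyloxy)benzyl]-5-{3-(benzyloxy)-5-[4-(benzyloxy)benzyl]phenyl}pent-2-enoate | COC(=O)/C(Cc1ccc(OCc2ccccc2)cc1)=C/CCc1cc(OCc2ccccc2)cc(Cc2ccc(OCc3ccccc3)cc2)c1
A12 | alternative 3 | all-trans (meso) 4,6-bis[4-(benzyloxy)benzyl]-5-(2-{3-(benzyloxy)-5-[4-(benzyloxy)benzyl]phenyl}ethyl)cyclohexane-1,3-dione | O=C1CC(=O)[C@H](Cc2ccc(OCc3ccccc3)cc2)[C@@H](CCc2cc(OCc3ccccc3)cc(Cc3ccc(OCc4ccccc4)cc3)c2)[C@@H]1Cc1ccc(OCc2ccccc2)cc1
A13 | alternative 3 | 4,6-bis[4-(benzyloxy)benzyl]-5-(2-{3-(benzyloxy)-5-[4-(benzyloxy)benzyl]phenyl}ethyl)benzene-1,3-diol | Oc1cc(O)c(Cc2ccc(OCc3ccccc3)cc2)c(CCc2cc(OCc3ccccc3)cc(Cc3ccc(OCc4ccccc4)cc3)c2)c1Cc1ccc(OCc2ccccc2)cc1
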